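Read the flat part of a run first: it shows how much of the charge stays out of the chains. Red and amber each held 0.25 mM of initiator, red with 0.029 M of free monomer and amber with 0.15 M. West and east hold 0.25 mM of initiator with 0.025 M and 0.10 M of free monomer, closed, stirred and isothermal, for 20 h.

- red (time / h: monomer in chains / %): 0.833: 36.9; 1.33: 37.0; 2.00: 36.5; 4.00: 37.0; 6.00: 36.6; 10.0: 36.6
- amber (time / h: monomer in chains / %): 1.50: 86.7; 3.00: 86.5; 5.00: 86.9; 6.00: 86.9; 8.00: 87.1; 10.0: 86.9

(each reading ± 0.3 percentage points)

1. which of the two ends with the longer chains by the average number of monomer units in a chain (chains begun, living or dead) ("neither" if they lie within 10%) (west / east / neither)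
2. average number of monomer units in a chain (chains begun, living or dead) at the end, west
3. average number of monomer units in a chain (chains begun, living or dead) at the end, east

I went down the time scales. On the first rung the chains fill, and this was over before the first readings, at 0.833 h in red and 1.50 h in amber, so I saw its end. On the second rung the plateau stays flat within the scatter of 0.3 percentage points up to 10.0 h. On the third rung lies the asked time, twice that last reading, and I assumed the plateau carried on.

At its last reading red left 0.0184 M of its charge outside the chains, and amber at its last reading 0.0196 M. I carried the red figure as the ceiling level, the monomer standing outside the chains on the plateau, which I read as the equilibrium monomer concentration. I chose red because the same scatter weighs 5.17 times as much in molar terms in amber.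

The average length is then the charge above the ceiling level divided by the chains begun. The runs don't show the chains, so I guessed one per initiator. That gave 26.5 for west and 326 for east, so east ends longer.

The forecast, a little apart from my figures, said east, with 27 (23 to 45) for west and 322 (300 to 520) for east, skewed upward since “if initiation is incomplete, the averages would be higher”.

The flask gave east, with 26.6 in west and 326 in east.

    free monomer + initiator → living end + monomer in chains (k = 0.0760 L mol⁻¹ s⁻¹)
    monomer in chains + living end → free monomer + living end, rate k2*[living end] as long as [monomer in chains] is above zero (k = 0.670 s⁻¹)
    free monomer + living end → monomer in chains + living end, rate k3*[living end]*[free monomer] (k = 37.0 L mol⁻¹ s⁻¹)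
    living end + monomer in chains → dead end (k = 0.0210 L mol⁻¹ s⁻¹)

The neighbour is east with 1.0 × 10⁻⁴ M of initiator. The same reckoning gave 816 for it, and the flask gave 781. It kept 22% of its free monomer, which is 0.0218 M, above the ceiling level, while its living ends stood at 0 M after 20.0 h.

(The runs are simulated with constants of no real substance.)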